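Assumption: (2S)‑naringenin of high ee is bought as the natural product; linalool is used as the cheap racemate because its carbinol centre is erased in step 5.

## Retrosynthetic overview

1. Target 11 ⇐ 10 by removal of the 7‑O‑silyl group.
2. 10 ⇐ 8: the C3'–C1'' bond comes from an aromatic Claisen [3,3] rearrangement of a 4'‑O‑(1‑methyl‑1‑alkylallyl) ether (key step).
3. 8 ⇐ 7 + 5: Pd‑catalysed tertiary O‑allylation of the free 4'‑OH of 7‑O‑TIPS‑(2S)‑naringenin.
4. 5 ⇐ linalool 1 (carbonate formation, then hydration of the remote alkene); 7 ⇐ (2S)‑naringenin 6.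
5. No ring is built: rings A, B, C and the C2 stereocentre are bought in 6 and carried through unchanged.

## Route

Step 1
Reactants: 1 (±)‑linalool
Product: 3 methyl linalyl carbonate (racemic), via lithium linalyl alkoxide 2 (not isolated)
Conditions: n‑BuLi (1.05 equiv), THF, −78 °C; ClCO2Me (1.2 equiv), −78 → 0 °C
Reagents that add atoms: methyl chloroformate, COC(Cl)=O
Why: Deprotonation of the tertiary alcohol and O‑acylation of the lithium alkoxide (carbonate formation) gives the tertiary allylic carbonate that later serves as the π‑allyl precursor.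

Step 2
Reactants: 3 methyl linalyl carbonate
Product: 5 methyl 7‑hydroxy‑3,7‑dimethyloct‑1‑en‑3‑yl carbonate (racemic), via acetoxymercurio alcohol 4 (not isolated)
Conditions: Hg(OAc)2 (1.0 equiv), THF/H2O 1:1, 0 °C, 30 min; then NaBH4, 1 M aq NaOH, 0 °C, 10 min
Reagents that add atoms: water, O
Why: Markovnikov oxymercuration–demercuration hydrates the electron‑rich trisubstituted alkene selectively, because the vinyl group is neopentylic and inductively deactivated by the allylic carbonate.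

Step 3
Reactants: 6 (2S)‑naringenin
Product: 7 (2S)‑7‑O‑triisopropylsilylnaringenin
Conditions: TIPSCl (1.05 equiv), imidazole (2.5 equiv), DMF, 0 °C, 2 h
Reagents that add atoms: triisopropylsilyl chloride, CC(C)[Si](Cl)(C(C)C)C(C)C
Why: Silyl ether formation goes to the most acidic phenol (7‑OH, para to the carbonyl), since the 5‑OH is hydrogen‑bonded to C4=O and the 4'‑OH is about two pKa units weaker; the weakly basic conditions do not open the chromanone, so C2 is untouched.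

Step 4
Reactants: 7 (2S)‑7‑O‑triisopropylsilylnaringenin; 5 methyl 7‑hydroxy‑3,7‑dimethyloct‑1‑en‑3‑yl carbonate (1.5 equiv)
Product: 8 (2S)‑7‑O‑triisopropylsilyl‑4'‑O‑(7‑hydroxy‑3,7‑dimethyloct‑1‑en‑3‑yl)naringenin (about 1:1 at the ether carbon)
Conditions: Pd(PPh3)4 (5 mol %), THF, 4 Å MS, 0 °C → rt, stopped at full conversion of 7
Reagents that add atoms: none
Why: In this base‑free Tsuji–Trost O‑allylation the carbonate ionises to a π‑allylpalladium/methoxide pair, the 4'‑phenoxide attacks the more substituted terminus to give the kinetic tertiary ether, and the new ether centre is uncontrolled but is destroyed in step 5.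

Step 5
Reactants: 8 (2S)‑7‑O‑triisopropylsilyl‑4'‑O‑(7‑hydroxy‑3,7‑dimethyloct‑1‑en‑3‑yl)naringenin
Product: 10 (2S)‑7‑O‑triisopropylsilyl‑3'‑[(2E)‑7‑hydroxy‑3,7‑dimethyloct‑2‑en‑1‑yl]naringenin, via ortho‑dienone 9 (not isolated)
Conditions: o‑xylene (0.05 M, degassed), 130 °C, sealed tube, 3 h; prep. HPLC to remove the 2Z isomer
Reagents that add atoms: none
Why: The aromatic Claisen ([3,3]‑sigmatropic) rearrangement through a chair transition state, followed by tautomerisation of dienone 9, forms the C3'–C1'' bond (C3' and C5' are equivalent) under neutral conditions that leave C2 untouched and create no stereocentre; the 2E alkene is expected as the major isomer (roughly 2–3:1, because methyl and CH2R differ little in size) and the 2Z isomer is separated.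

Step 6
Reactants: 10 (2S)‑7‑O‑triisopropylsilyl‑3'‑[(2E)‑7‑hydroxy‑3,7‑dimethyloct‑2‑en‑1‑yl]naringenin
Product: 11 (2S)‑5,7‑dihydroxy‑2‑{4‑hydroxy‑3‑[(2E)‑7‑hydroxy‑3,7‑dimethyloct‑2‑en‑1‑yl]phenyl}chroman‑4‑one (target)
Conditions: TBAF (1.1 equiv), AcOH (1.5 equiv), THF, 0 °C, 20 min
Reagents that add atoms: none
Why: Fluoride desilylation cleaves the aryl O–Si bond, and the acetic acid buffer keeps the medium too weakly basic for retro‑oxa‑Michael opening of the flavanone, so C2 stays (S) and the alkene and tertiary alcohol are unaffected.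

## Compound list

1 | (±)‑linalool (3,7‑dimethylocta‑1,6‑dien‑3‑ol) | CC(C)=CCCC(C)(O)C=C | starting material
2 | lithium linalyl alkoxide | [Li+].[O-]C(C)(C=C)CCC=C(C)C | intermediate (not isolated)
3 | methyl linalyl carbonate, racemic | CC(C)=CCCC(C)(OC(=O)OC)C=C | intermediate
4 | 6‑(acetoxymercurio)‑7‑hydroxy‑3,7‑dimethyloct‑1‑en‑3‑yl methyl carbonate | CC(C)(O)C([Hg]OC(C)=O)CCC(C)(OC(=O)OC)C=C | intermediate (not isolated)
5 | methyl 7‑hydroxy‑3,7‑dimethyloct‑1‑en‑3‑yl carbonate, racemic | CC(C)(O)CCCC(C)(OC(=O)OC)C=C | intermediate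
6 | (2S)‑naringenin | Oc1ccc([C@@H]2CC(=O)c3c(O)cc(O)cc3O2)cc1 | starting material
7 | (2S)‑5‑hydroxy‑2‑(4‑hydroxyphenyl)‑7‑(triisopropylsilyloxy)chroman‑4‑one | Oc1ccc([C@@H]2CC(=O)c3c(O)cc(O[Si](C(C)C)(C(C)C)C(C)C)cc3O2)cc1 | intermediate
8 | (2S)‑5‑hydroxy‑2‑{4‑[(7‑hydroxy‑3,7‑dimethyloct‑1‑en‑3‑yl)oxy]phenyl}‑7‑(triisopropylsilyloxy)chroman‑4‑one, both epimers at the ether carbon | C=CC(C)(CCCC(C)(C)O)Oc1ccc([C@@H]2CC(=O)c3c(O)cc(O[Si](C(C)C)(C(C)C)C(C)C)cc3O2)cc1 | intermediate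
9 | 6‑[(2E)‑7‑hydroxy‑3,7‑dimethyloct‑2‑enyl]‑4‑[(2S)‑5‑hydroxy‑4‑oxo‑7‑(triisopropylsilyloxy)chroman‑2‑yl]cyclohexa‑2,4‑dien‑1‑one | O=C1C=CC([C@@H]2CC(=O)c3c(O)cc(O[Si](C(C)C)(C(C)C)C(C)C)cc3O2)=CC1C/C=C(\C)CCCC(C)(C)O | intermediate (not isolated)
10 | (2S)‑5‑hydroxy‑2‑{4‑hydroxy‑3‑[(2E)‑7‑hydroxy‑3,7‑dimethyloct‑2‑en‑1‑yl]phenyl}‑7‑(triisopropylsilyloxy)chroman‑4‑one | C/C(=C\Cc1cc([C@@H]2CC(=O)c3c(O)cc(O[Si](C(C)C)(C(C)C)C(C)C)cc3O2)ccc1O)CCCC(C)(C)O | intermediate
11 | (2S)‑5,7‑dihydroxy‑2‑{4‑hydroxy‑3‑[(2E)‑7‑hydroxy‑3,7‑dimethyloct‑2‑en‑1‑yl]phenyl}chroman‑4‑one | C/C(=C\Cc1cc([C@@H]2CC(=O)c3c(O)cc(O)cc3O2)ccc1O)CCCC(C)(C)O | target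

## Step count and risks

Total steps: 6. Longest linear sequence: 5 steps (1 → 3 → 5 → 8 → 10 → 11); 4 steps from naringenin 6.

**Step 5 (Claisen rearrangement).** The E/Z ratio is the main weakness, and the tertiary ether can also eliminate back to phenol 7. The fallback sets out from 7 and comes back at 10, taking the alkene geometry from a purchased E‑allyl unit. Geranyl acetate is hydrated at its 6,7‑alkene (Hg(OAc)2, aq THF; NaBH4, 3 M NaOH, which also cleaves the acetate) to give (2E)‑3,7‑dimethyloct‑2‑ene‑1,7‑diol F1. Mitsunobu etherification of 7 with the primary allylic OH of F1 (PPh3, DIAD, THF, 0 °C) gives (2S)‑7‑O‑triisopropylsilyl‑4'‑O‑[(2E)‑7‑hydroxy‑3,7‑dimethyloct‑2‑enyl]naringenin F2. A clay‑promoted 1,3‑O→C allyl shift (montmorillonite K10, CH2Cl2, 0 °C) then moves the intact E‑allyl unit to C3' and returns to 10. This shift runs through a tight ion pair, so the free tertiary alcohol may trap the allyl cation as a tetrahydropyran; the reaction is run cold and stopped early.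

**Step 4 (Pd O‑allylation).** The risks are linear instead of branched ether, and Pd‑mediated re‑ionisation of 8. The fallback sets out from 7 and comes back at 8 through an alkyne. Commercial 6‑hydroxy‑6‑methylheptan‑2‑one and ethynylmagnesium bromide (2.2 equiv, THF, 0 °C) give 3,7‑dimethyloct‑1‑yne‑3,7‑diol F3. Treatment with TFAA/DBU (MeCN, −5 °C) gives in situ 3,7‑dimethyloct‑1‑yne‑3,7‑diyl bis(trifluoroacetate) F4. Adding 7 and CuCl2·2H2O (1 mol %) at 0 °C displaces only the propargylic ester and gives the 4'‑O‑propargyl ether still carrying the remote trifluoroacetate F5. NaHCO3 in MeOH frees the tertiary alcohol to give (2S)‑7‑O‑triisopropylsilyl‑4'‑O‑(7‑hydroxy‑3,7‑dimethyloct‑1‑yn‑3‑yl)naringenin F6. Lindlar semi‑hydrogenation (H2, Pd/CaCO3–Pb, quinoline, EtOAc) returns to 8. The DBU contact must be kept short and cold to protect C2.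

**Step 2 (oxymercuration of 3).** The risks are attack at the vinyl group, Hg‑induced allylic transposition and carbonate loss in the basic demercuration. The fallback sets out from 3 (with 7) and comes back at 8 by postponing the hydration. Carbonate 3 itself is coupled with 7 under the step‑4 conditions to give (2S)‑7‑O‑triisopropylsilyl‑4'‑O‑(3,7‑dimethylocta‑1,6‑dien‑3‑yl)naringenin F7. The remote trisubstituted alkene of F7 is then hydrated by a Mukaiyama hydration (Co(acac)2 cat., PhSiH3, O2, i‑PrOH/THF, rt), in which hydrogen‑atom transfer favours the tertiary radical over the hindered vinyl group, to return to 8.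

Further compounds

F1 | step 5 | (2E)‑3,7‑dimethyloct‑2‑ene‑1,7‑diol | C/C(=C\CO)CCCC(C)(C)O
F2 | step 5 | (2S)‑5‑hydroxy‑2‑{4‑[(2E)‑7‑hydroxy‑3,7‑dimethyloct‑2‑enyloxy]phenyl}‑7‑(triisopropylsilyloxy)chroman‑4‑one | C/C(=C\COc1ccc([C@@H]2CC(=O)c3c(O)cc(O[Si](C(C)C)(C(C)C)C(C)C)cc3O2)cc1)CCCC(C)(C)O
F3 | step 4 | 3,7‑dimethyloct‑1‑yne‑3,7‑diol (racemic) | C#CC(C)(O)CCCC(C)(C)O
F4 | step 4 | 3,7‑dimethyloct‑1‑yne‑3,7‑diyl bis(trifluoroacetate) | C#CC(C)(OC(=O)C(F)(F)F)CCCC(C)(C)OC(=O)C(F)(F)F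
F5 | step 4 | (2S)‑5‑hydroxy‑2‑{4‑[(3,7‑dimethyl‑7‑(trifluoroacetoxy)oct‑1‑yn‑3‑yl)oxy]phenyl}‑7‑(triisopropylsilyloxy)chroman‑4‑one | C#CC(C)(CCCC(C)(C)OC(=O)C(F)(F)F)Oc1ccc([C@@H]2CC(=O)c3c(O)cc(O[Si](C(C)C)(C(C)C)C(C)C)cc3O2)cc1
F6 | step 4 | (2S)‑5‑hydroxy‑2‑{4‑[(7‑hydroxy‑3,7‑dimethyloct‑1‑yn‑3‑yl)oxy]phenyl}‑7‑(triisopropylsilyloxy)chroman‑4‑one | C#CC(C)(CCCC(C)(C)O)Oc1ccc([C@@H]2CC(=O)c3c(O)cc(O[Si](C(C)C)(C(C)C)C(C)C)cc3O2)cc1
F7 | step 2 | (2S)‑5‑hydroxy‑2‑{4‑[(3,7‑dimethylocta‑1,6‑dien‑3‑yl)oxy]phenyl}‑7‑(triisopropylsilyloxy)chroman‑4‑one | C=CC(C)(CCC=C(C)C)Oc1ccc([C@@H]2CC(=O)c3c(O)cc(O[Si](C(C)C)(C(C)C)C(C)C)cc3O2)cc1
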